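**Retrosynthetic overview**

1. Target 21 ⇐ O-demethylation, C3 desilylation and C1 bridgehead acylation from the bicyclo[3.3.1]non-3-ene-2,9-dione methyl enol ether 17 (C3 blocked by silicon meanwhile).
2. 17 ⇐ oxidative semipinacol ring expansion of the cis-fused cyclopentane/cyclohexenone 15: C8 shifts from C9 to C1, so the cyclopentane C5–C6–C7–C8–C9 becomes the six-membered ring C1–C9–C5–C6–C7–C8 and the fused skeleton becomes the bridged one.
3. Enabling feature: the ring-fusion carbinol C9 is flanked by the quaternary C8 of the five-membered ring and by C1H2–C2=O, the only enolisable position of the six-membered ring (a β-hydroxy ketone), so a leaving group on C1 can stand antiperiplanar to the C8–C9 bond.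
4. 15 ⇐ dianion aldol (C1–C9) of triketone 13 ⇐ cyclopentanone 10 by C5 acetylation, then C5 prenylation anti to the C7 prenyl group, then chain acetylation (acyl before prenyl puts the C2–C4 bridge syn to the C7 prenyl group, as the target requires).
5. 10 ⇐ 2-methylcyclopent-2-enone by copper-catalysed asymmetric conjugate addition (C7), enolate alkylation (C8) and alkene isomerisation. Ring order: cyclopentane (bought), six-membered dione ring (step 9), ring expansion to the bicycle (step 10).

Key step: step 10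

Remark on the chemistry: locants C1–C9 are those of the bicyclo[3.3.1]nonane of 21 (C1 acyl bridgehead, C2 ketone, C3, C4 enol carbon, C5 prenyl bridgehead, C6 CH2, C7 CH-prenyl, C8 quaternary, C9 bridging ketone) and are kept for all intermediates. 21 is one of two interconverting enol tautomers and is obtained as that equilibrium mixture. Its C7 prenyl group is endo, that is syn to the C2–C4 bridge.

**Route**

Step 1
Reactants: 1 5-bromo-2-methylpent-2-ene
Product: 2 5-iodo-2-methylpent-2-ene
Conditions: NaI, acetone, reflux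
Reagents that add atoms: sodium iodide, [Na+].[I-]
Why: Finkelstein halide exchange at a primary carbon, driven by precipitation of NaBr, gives the more reactive alkylating agent for step 4.

Step 2
Reactants: 3 4-bromo-2-methylbut-1-ene
Product: 4 (3-methylbut-3-en-1-yl)magnesium bromide (Et2O solution, titrated, used directly)
Conditions: Mg turnings, cat. I2, Et2O, reflux
Reagents that add atoms: magnesium, [Mg]
Why: Grignard formation from a primary homoallylic bromide gives a masked prenyl nucleophile that, unlike a prenyl metal, transfers without allylic transposition.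

Step 3
Reactants: 5 2-methylcyclopent-2-en-1-one; 4 (3-methylbut-3-en-1-yl)magnesium bromide
Product: 7 (S)-trimethyl{[2-methyl-3-(3-methylbut-3-en-1-yl)cyclopent-1-en-1-yl]oxy}silane, via magnesium enolate 6 (not isolated)
Conditions: Cu(OTf)2 (3 mol %), leucinol-derived N-mesityl hydroxyalkyl imidazolinium salt (chiral NHC precursor, 4 mol %), Et2O, −30 °C; then Me3SiCl, Et3N, DMPU, −30 °C → rt
Reagents that add atoms: chlorotrimethylsilane, C[Si](C)(C)Cl
Why: Copper-catalysed asymmetric conjugate addition of a Grignard reagent to an α-substituted cyclic enone sets C7 through the enone face selected by the chiral NHC–copper complex (ligand antipode chosen to give the S centre, enantiomeric purity to be verified at 9), and silylation fixes the enolate regiospecifically.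

Step 4
Reactants: 7 (S)-trimethyl{[2-methyl-3-(3-methylbut-3-en-1-yl)cyclopent-1-en-1-yl]oxy}silane; 2 5-iodo-2-methylpent-2-ene
Product: 9 (2R,3S)-2-methyl-3-(3-methylbut-3-en-1-yl)-2-(4-methylpent-3-en-1-yl)cyclopentan-1-one, via lithium enolate 8 (not isolated)
Conditions: MeLi, THF, 0 °C; then DMPU, 2, −40 °C → rt
Reagents that add atoms: none
Why: Regiospecific enolate regeneration from the silyl enol ether and alkylation build the quaternary C8, the iodide entering anti to the adjacent C7 side chain (homoprenyl trans to the C7 substituent).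

Step 5
Reactants: 9 (2R,3S)-2-methyl-3-(3-methylbut-3-en-1-yl)-2-(4-methylpent-3-en-1-yl)cyclopentan-1-one
Product: 10 (2R,3R)-2-methyl-3-(3-methylbut-2-en-1-yl)-2-(4-methylpent-3-en-1-yl)cyclopentan-1-one
Conditions: Co(salen)Cl (3 mol %; salen = N,N'-bis(3,5-di-tert-butylsalicylidene)cyclohexane-1,2-diamine dianion), PhSiH3 (6 mol %), benzene, rt
Reagents that add atoms: none
Why: Cobalt-hydride hydrogen-atom-transfer isomerisation moves the 1,1-disubstituted double bond one position into the trisubstituted prenyl position (the thermodynamic sink) and should leave the homoprenyl alkene and both stereocentres untouched (the C3 descriptor changes from S to R only through CIP priorities).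

Step 6
Reactants: 10 (2R,3R)-2-methyl-3-(3-methylbut-2-en-1-yl)-2-(4-methylpent-3-en-1-yl)cyclopentan-1-one
Product: 11 (2R,3S)-5-acetyl-2-methyl-3-(3-methylbut-2-en-1-yl)-2-(4-methylpent-3-en-1-yl)cyclopentan-1-one (C5 epimers, partly enolised)
Conditions: MgBr2·OEt2, i-Pr2NEt, AcCl, CH2Cl2, 0 °C → rt
Reagents that add atoms: acetyl chloride, CC(=O)Cl
Why: Soft-enolisation C-acylation, in which the magnesium enolate can form only toward C5 (C8 is quaternary), places the future C4 on C5 before the prenyl group.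

Step 7
Reactants: 11 (2R,3S)-5-acetyl-2-methyl-3-(3-methylbut-2-en-1-yl)-2-(4-methylpent-3-en-1-yl)cyclopentan-1-one
Product: 12 (2R,3S,5S)-5-acetyl-2-methyl-3,5-bis(3-methylbut-2-en-1-yl)-2-(4-methylpent-3-en-1-yl)cyclopentan-1-one
Conditions: K2CO3, prenyl bromide, acetone, rt → 40 °C
Reagents that add atoms: 1-bromo-3-methylbut-2-ene (prenyl bromide), CC(C)=CCBr
Why: C-alkylation of the stabilised 2-acylcyclopentanone enolate, with the bromide approaching the planar C5 from the face anti to the C7 prenyl group and the C8 methyl group, should leave the acetyl group syn to the C7 prenyl group.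

Step 8
Reactants: 12 (2R,3S,5S)-5-acetyl-2-methyl-3,5-bis(3-methylbut-2-en-1-yl)-2-(4-methylpent-3-en-1-yl)cyclopentan-1-one
Product: 13 (2R,3S,5S)-2-methyl-3,5-bis(3-methylbut-2-en-1-yl)-2-(4-methylpent-3-en-1-yl)-5-(3-oxobutanoyl)cyclopentan-1-one
Conditions: MgBr2·OEt2, i-Pr2NEt, AcCl, CH2Cl2, rt
Reagents that add atoms: acetyl chloride, CC(=O)Cl
Why: Second soft-enolisation C-acylation at the acetyl CH3, the only enolisable position of 12, with a non-nucleophilic amine base that avoids retro-Claisen cleavage of the 2,2-disubstituted 1,3-diketone.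

Step 9
Reactants: 13 (2R,3S,5S)-2-methyl-3,5-bis(3-methylbut-2-en-1-yl)-2-(4-methylpent-3-en-1-yl)-5-(3-oxobutanoyl)cyclopentan-1-one
Product: 15 (1R,2S,3aR,7aR)-7a-hydroxy-4-methoxy-1-methyl-1-(4-methylpent-3-en-1-yl)-2,3a-bis(3-methylbut-2-en-1-yl)-1,2,3,3a,7,7a-hexahydro-6H-inden-6-one, via dilithium aldolate 14 (not isolated)
Conditions: LiN(i-Pr)2 (2.3 equiv), THF, −78 → 0 °C; then Me2SO4, DMPU, −78 → 0 °C; then H2O
Reagents that add atoms: dimethyl sulfate, COS(=O)(=O)OC
Why: Twofold deprotonation (C3, then terminal C1H3) gives the 1,3-diketone dianion whose terminal carbon adds to the C9 ketone in a 6-exo-trig aldol closure that is necessarily cis-fused, and the diketonate should then be O-methylated at O4 because O2 is held in a six-membered lithium chelate with the C9 alkoxide.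

Step 10
Reactants: 15 (1R,2S,3aR,7aR)-7a-hydroxy-4-methoxy-1-methyl-1-(4-methylpent-3-en-1-yl)-2,3a-bis(3-methylbut-2-en-1-yl)-1,2,3,3a,7,7a-hexahydro-6H-inden-6-one
Product: 17 (1R,5S,7S,8R)-4-methoxy-8-methyl-8-(4-methylpent-3-en-1-yl)-5,7-bis(3-methylbut-2-en-1-yl)bicyclo[3.3.1]non-3-ene-2,9-dione, via C1 methoxy(phenyl)iodane 16 (not isolated)
Conditions: PhI(OAc)2, KOH, MeOH, −10 → 0 °C
Reagents that add atoms: none
Why: Mechanism: KOH/MeOH turns PhI(OAc)2 into PhI(OMe)2 and 15 into its C1 enolate (C1 is the only α-carbon with hydrogen, C3 being vinylic and C5 quaternary), which is iodanylated axially to 16, whereupon the C9 alkoxide drives a 1,2-shift of the antiperiplanar C8–C9 bond to C1 with loss of PhI and unveils the C9 ketone. Closest known reaction type: hypervalent-iodine α-functionalisation of ketone enolates in basic methanol, diverted into a semipinacol ring expansion of a β-hydroxy ketone. Ring closure: the six-membered ring C1–C9–C5–C6–C7–C8 is closed not by a Baldwin-type cyclisation but by ring enlargement of the cyclopentane through a suprafacial 1,2-alkyl shift (C1–C8 forms as C8–C9 breaks), which turns the fused bicyclo[4.3.0] skeleton into the bridged bicyclo[3.3.1] skeleton. Stereocontrol: the new C1 centre is dictated by the cis ring fusion, because C8 can reach C1 only on its own side of the six-membered ring (inversion at C1), and C8 keeps its configuration because the migrating bond never leaves it. Selectivity needed: C8 migration must beat C5 migration (contraction of the six-membered ring) and oxirane closure by the C9 oxygen; the tertiary, electron-rich C8 should migrate better than C5, which carries the electron-poor C4, and axial attack of the iodane anti to a pseudoaxial C8 on C9 places the C8–C9 bond antiperiplanar to the C–I bond.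

Step 11
Reactants: 17 (1R,5S,7S,8R)-4-methoxy-8-methyl-8-(4-methylpent-3-en-1-yl)-5,7-bis(3-methylbut-2-en-1-yl)bicyclo[3.3.1]non-3-ene-2,9-dione
Product: 18 (1S,5S,7S,8R)-4-methoxy-8-methyl-8-(4-methylpent-3-en-1-yl)-5,7-bis(3-methylbut-2-en-1-yl)-3-(trimethylsilyl)bicyclo[3.3.1]non-3-ene-2,9-dione
Conditions: LiN(i-Pr)2, Me3SiCl (in situ quench), THF, −78 °C
Reagents that add atoms: chlorotrimethylsilane, C[Si](C)(C)Cl
Why: Kinetic lithiation of the vinylic C3–H of the vinylogous ester with in situ silylation blocks the position that would otherwise compete with the bridgehead in step 12, without touching a stereocentre (the C1 descriptor changes only through CIP priorities).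

Step 12
Reactants: 18 (1S,5S,7S,8R)-4-methoxy-8-methyl-8-(4-methylpent-3-en-1-yl)-5,7-bis(3-methylbut-2-en-1-yl)-3-(trimethylsilyl)bicyclo[3.3.1]non-3-ene-2,9-dione
Product: 19 (1R,5S,7S,8R)-4-methoxy-8-methyl-8-(4-methylpent-3-en-1-yl)-5,7-bis(3-methylbut-2-en-1-yl)-1-(2-methylpropanoyl)-3-(trimethylsilyl)bicyclo[3.3.1]non-3-ene-2,9-dione
Conditions: LiN(i-Pr)2, THF, −78 °C; then i-PrCOCl, −78 → −20 °C
Reagents that add atoms: 2-methylpropanoyl chloride (isobutyryl chloride), CC(C)C(=O)Cl
Why: Bridgehead lithiation at C1, acidified by the flanking C2 and C9 carbonyl groups, followed by C-acylation, with the cage fixing the configuration of the new quaternary C1 because the electrophile can only enter along the former C1–H bond.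

Step 13
Reactants: 19 (1R,5S,7S,8R)-4-methoxy-8-methyl-8-(4-methylpent-3-en-1-yl)-5,7-bis(3-methylbut-2-en-1-yl)-1-(2-methylpropanoyl)-3-(trimethylsilyl)bicyclo[3.3.1]non-3-ene-2,9-dione
Product: 20 (1S,5S,7S,8R)-4-methoxy-8-methyl-8-(4-methylpent-3-en-1-yl)-5,7-bis(3-methylbut-2-en-1-yl)-1-(2-methylpropanoyl)bicyclo[3.3.1]non-3-ene-2,9-dione
Conditions: Bu4NF, AcOH, THF, 0 °C → rt
Reagents that add atoms: none
Why: Fluoride-induced protodesilylation of the α-silyl enone returns the C3–H, and buffering with acetic acid protects the non-enolisable triacylmethane at C1 from retro-Claisen cleavage.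

Step 14
Reactants: 20 (1S,5S,7S,8R)-4-methoxy-8-methyl-8-(4-methylpent-3-en-1-yl)-5,7-bis(3-methylbut-2-en-1-yl)-1-(2-methylpropanoyl)bicyclo[3.3.1]non-3-ene-2,9-dione
Product: 21 (1S,5S,7S,8R)-4-hydroxy-8-methyl-8-(4-methylpent-3-en-1-yl)-5,7-bis(3-methylbut-2-en-1-yl)-1-(2-methylpropanoyl)bicyclo[3.3.1]non-3-ene-2,9-dione
Conditions: LiCl, DMSO, 120 °C; then dilute aq. HCl, 0 °C
Reagents that add atoms: none
Why: Krapcho-type SN2 demethylation of the vinylogous methyl ester by chloride liberates the enolised 1,3-diketone without touching the four stereocentres or the prenyl groups.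

**Compound list**

1 | 5-bromo-2-methylpent-2-ene | CC(C)=CCCBr | starting material
2 | 5-iodo-2-methylpent-2-ene | CC(C)=CCCI | intermediate
3 | 4-bromo-2-methylbut-1-ene | CC(=C)CCBr | starting material
4 | (3-methylbut-3-en-1-yl)magnesium bromide | CC(=C)CC[Mg]Br | intermediate
5 | 2-methylcyclopent-2-en-1-one | CC1=CCCC1=O | starting material
6 | bromomagnesium (S)-2-methyl-3-(3-methylbut-3-en-1-yl)cyclopent-1-en-1-olate | CC1=C(O[Mg]Br)CC[C@@H]1CCC(C)=C | intermediate (not isolated)
7 | (S)-trimethyl{[2-methyl-3-(3-methylbut-3-en-1-yl)cyclopent-1-en-1-yl]oxy}silane | CC1=C(O[Si](C)(C)C)CC[C@@H]1CCC(C)=C | intermediate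
8 | lithium (S)-2-methyl-3-(3-methylbut-3-en-1-yl)cyclopent-1-en-1-olate | [Li+].CC1=C([O-])CC[C@@H]1CCC(C)=C | intermediate (not isolated)
9 | (2R,3S)-2-methyl-3-(3-methylbut-3-en-1-yl)-2-(4-methylpent-3-en-1-yl)cyclopentan-1-one | CC(C)=CCC[C@]1(C)[C@@H](CCC(C)=C)CCC1=O | intermediate
10 | (2R,3R)-2-methyl-3-(3-methylbut-2-en-1-yl)-2-(4-methylpent-3-en-1-yl)cyclopentan-1-one | CC(C)=CCC[C@]1(C)[C@@H](CC=C(C)C)CCC1=O | intermediate
11 | (2R,3S)-5-acetyl-2-methyl-3-(3-methylbut-2-en-1-yl)-2-(4-methylpent-3-en-1-yl)cyclopentan-1-one (C5 epimers) | CC(C)=CCC[C@]1(C)[C@@H](CC=C(C)C)CC(C(C)=O)C1=O | intermediate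
12 | (2R,3S,5S)-5-acetyl-2-methyl-3,5-bis(3-methylbut-2-en-1-yl)-2-(4-methylpent-3-en-1-yl)cyclopentan-1-one | CC(C)=CCC[C@]1(C)[C@@H](CC=C(C)C)C[C@@](CC=C(C)C)(C(C)=O)C1=O | intermediate
13 | (2R,3S,5S)-2-methyl-3,5-bis(3-methylbut-2-en-1-yl)-2-(4-methylpent-3-en-1-yl)-5-(3-oxobutanoyl)cyclopentan-1-one | CC(C)=CCC[C@]1(C)[C@@H](CC=C(C)C)C[C@@](CC=C(C)C)(C(=O)CC(C)=O)C1=O | intermediate
14 | dilithium aldolate (C9 alkoxide and C2–C4 diketonate) of the cis-fused 7a-hydroxy-hexahydroindene-4,6-dione, i.e. 15 without its O-methyl group | [Li+].[Li+].CC(C)=CCC[C@]1(C)[C@@H](CC=C(C)C)C[C@@]2(CC=C(C)C)C([O-])=CC(=O)C[C@@]12[O-] | intermediate (not isolated)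
15 | (1R,2S,3aR,7aR)-7a-hydroxy-4-methoxy-1-methyl-1-(4-methylpent-3-en-1-yl)-2,3a-bis(3-methylbut-2-en-1-yl)-1,2,3,3a,7,7a-hexahydro-6H-inden-6-one | CC(C)=CCC[C@]1(C)[C@@H](CC=C(C)C)C[C@@]2(CC=C(C)C)C(OC)=CC(=O)C[C@@]12O | intermediate
16 | 7-[methoxy(phenyl)-λ3-iodanyl] derivative of 15 (iodane on C1, anti to the C8–C9 bond) | CC(C)=CCC[C@]1(C)[C@@H](CC=C(C)C)C[C@@]2(CC=C(C)C)C(OC)=CC(=O)[C@H]([I](OC)c3ccccc3)[C@@]12O | intermediate (not isolated)
17 | (1R,5S,7S,8R)-4-methoxy-8-methyl-8-(4-methylpent-3-en-1-yl)-5,7-bis(3-methylbut-2-en-1-yl)bicyclo[3.3.1]non-3-ene-2,9-dione | CC(C)=CCC[C@]1(C)[C@@H](CC=C(C)C)C[C@]2(CC=C(C)C)C(=O)[C@H]1C(=O)C=C2OC | intermediate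
18 | (1S,5S,7S,8R)-4-methoxy-8-methyl-8-(4-methylpent-3-en-1-yl)-5,7-bis(3-methylbut-2-en-1-yl)-3-(trimethylsilyl)bicyclo[3.3.1]non-3-ene-2,9-dione | CC(C)=CCC[C@]1(C)[C@@H](CC=C(C)C)C[C@]2(CC=C(C)C)C(=O)[C@H]1C(=O)C([Si](C)(C)C)=C2OC | intermediate
19 | (1R,5S,7S,8R)-4-methoxy-8-methyl-8-(4-methylpent-3-en-1-yl)-5,7-bis(3-methylbut-2-en-1-yl)-1-(2-methylpropanoyl)-3-(trimethylsilyl)bicyclo[3.3.1]non-3-ene-2,9-dione | CC(C)=CCC[C@]1(C)[C@@H](CC=C(C)C)C[C@]2(CC=C(C)C)C(=O)[C@@]1(C(=O)C(C)C)C(=O)C([Si](C)(C)C)=C2OC | intermediate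
20 | (1S,5S,7S,8R)-4-methoxy-8-methyl-8-(4-methylpent-3-en-1-yl)-5,7-bis(3-methylbut-2-en-1-yl)-1-(2-methylpropanoyl)bicyclo[3.3.1]non-3-ene-2,9-dione | CC(C)=CCC[C@]1(C)[C@@H](CC=C(C)C)C[C@]2(CC=C(C)C)C(=O)[C@@]1(C(=O)C(C)C)C(=O)C=C2OC | intermediate
21 | (1S,5S,7S,8R)-4-hydroxy-8-methyl-8-(4-methylpent-3-en-1-yl)-5,7-bis(3-methylbut-2-en-1-yl)-1-(2-methylpropanoyl)bicyclo[3.3.1]non-3-ene-2,9-dione | CC(C)=CCC[C@]1(C)[C@@H](CC=C(C)C)C[C@]2(CC=C(C)C)C(=O)[C@@]1(C(=O)C(C)C)C(=O)C=C2O | target

**Step count and risks**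

Total step count: 14. Longest linear sequence: 13 steps (steps 2 to 14, from 4-bromo-2-methylbut-1-ene); step 1 is a one-step side branch.

Steps most likely to fail:

Step 10. In this C7-endo series the C1 epimer of the iodane may place the C9 oxygen, not the C8–C9 bond, antiperiplanar to the C1–I bond, so that oxirane closure, migration of C5 (contraction of the six-membered ring) or retro-aldol opening outruns the wanted shift. The fallback sets out from 15 and comes back at 17 by a carbenoid version of the same 1,2-shift, which needs no antiperiplanar leaving group. LiN(SiMe3)2 (2.2 equiv) and 2,2,2-trifluoroethyl trifluoroacetate in THF at −78 °C would give the C1-trifluoroacetyl ketone F1. Detrifluoroacetylative Regitz diazo transfer (MsN3, Et3N, H2O, MeCN) would give the C1-diazo β-hydroxy ketone F2. Rh2(OAc)4 (1 mol %) in CH2Cl2 at rt should then trigger migration of C8 from C9 to the rhodium carbenoid carbon with loss of nitrogen and deliver 17.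

Step 7. Prenyl bromide may attack the planar C5 on the wrong face (syn to the C7 prenyl group), or on oxygen. The fallback sets out from 11 and comes back at 12 under catalyst control. A Tsuji–Trost allylation with [Pd(allyl)Cl]2 (2.5 mol %, source of zerovalent palladium), the antipode of N,N'-(cyclohexane-1,2-diyl)bis[2-(diphenylphosphanyl)benzamide] matched to the 5S face, allyl acetate and Cs2CO3 in CH2Cl2 would give the 5-allyl ketone F3. Cross-metathesis of F3 with 2-methylbut-2-ene (as solvent) and the second-generation Grubbs catalyst RuCl2(=CHPh)(PCy3)(H2IMes) at 40 °C would then turn allyl into prenyl and give 12.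

Step 12. Lithiation at the hindered C1 bridgehead next to the quaternary C8 may be incomplete, or the bridgehead anion may deprotonate the acid chloride instead of being acylated. The fallback sets out from 18 and comes back at 19 in three operations. LiN(i-Pr)2 then I2 in THF at −78 °C would give the bridgehead iodide F4. Iodine–magnesium exchange with i-PrMgCl at −78 °C and addition to 2-methylpropanal would give the carbinol F5. Dess–Martin oxidation in CH2Cl2 would give 19.

Further compounds

F1 | step 10 | 7-(2,2,2-trifluoroacetyl) derivative of 15 (C1 epimers, enolised) | CC(C)=CCC[C@]1(C)[C@@H](CC=C(C)C)C[C@@]2(CC=C(C)C)C(OC)=CC(=O)C(C(=O)C(F)(F)F)[C@@]12O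
F2 | step 10 | 7-diazo derivative of 15 (α-diazo β-hydroxy ketone) | CC(C)=CCC[C@]1(C)[C@@H](CC=C(C)C)C[C@@]2(CC=C(C)C)C(OC)=CC(=O)C(=[N+]=[N-])[C@@]12O
F3 | step 7 | (2R,3S,5S)-5-acetyl-2-methyl-3-(3-methylbut-2-en-1-yl)-2-(4-methylpent-3-en-1-yl)-5-(prop-2-en-1-yl)cyclopentan-1-one | CC(C)=CCC[C@]1(C)[C@@H](CC=C(C)C)C[C@@](CC=C)(C(C)=O)C1=O
F4 | step 12 | (1R,5S,7S,8R)-1-iodo-4-methoxy-8-methyl-8-(4-methylpent-3-en-1-yl)-5,7-bis(3-methylbut-2-en-1-yl)-3-(trimethylsilyl)bicyclo[3.3.1]non-3-ene-2,9-dione | CC(C)=CCC[C@]1(C)[C@@H](CC=C(C)C)C[C@]2(CC=C(C)C)C(=O)[C@@]1(I)C(=O)C([Si](C)(C)C)=C2OC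
F5 | step 12 | (1R,5S,7S,8R)-1-(1-hydroxy-2-methylpropyl)-4-methoxy-8-methyl-8-(4-methylpent-3-en-1-yl)-5,7-bis(3-methylbut-2-en-1-yl)-3-(trimethylsilyl)bicyclo[3.3.1]non-3-ene-2,9-dione (carbinol epimers) | CC(C)=CCC[C@]1(C)[C@@H](CC=C(C)C)C[C@]2(CC=C(C)C)C(=O)[C@@]1(C(O)C(C)C)C(=O)C([Si](C)(C)C)=C2OC
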